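Ring atoms are called O1, C2 (carbonyl), C3, C4, C5 and C6. The dihydropyranone is opened at O1–C2 to a (Z)-2-ene-1,5-diol, which is cut at C2–C3 and C5–C6. One boron atom makes both bonds in one flask. A lithiated allylic carbamate (C3–C5 with the homoprenyl arm) captures diborylmethane, and its CH2B group (C2) shifts onto C3. The tertiary allylboronate formed then delivers C5 to the aldehyde carbon (C6) of a nerol-derived enal. The step exploits the homoallylic relation between the C6 carbinol and the trisubstituted C3=C4 alkene of the ring, and it relays the C3 configuration to C6. Oxidative lactonisation and desilylation finish.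

Key step: step 11

Labels: Cα and Cβ are the two alkene carbons of the side chain next to C6 (Cα is bound to C6).
Assumption: the pinacol boronic ester is taken to borylate the lithiated allylic carbamate with retention, as is usual for pinacol esters. If it inverts, the other tartrate enantiomer in the kinetic resolution supplies the required antipode.

Step 1
Reactants: 1 nerol
Product: 2 neryl tert-butyldiphenylsilyl ether
Conditions: TBDPSCl, imidazole, CH2Cl2, 0 °C to rt
Reagents that add atoms: tert-butyldiphenylsilyl chloride, CC(C)(C)[Si](Cl)(c1ccccc1)c1ccccc1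
Why: Standard silylation of the primary allylic alcohol, using the acid-tolerant TBDPS group because it must outlast the periodic acid of step 3 and all later hydride, oxidant and organoboron steps; no stereo-element is touched.

Step 2
Reactants: 2 neryl tert-butyldiphenylsilyl ether
Product: 3 racemic 6,7-epoxide of 2
Conditions: mCPBA (1.0 equiv), CH2Cl2, −20 °C
Reagents that add atoms: 3-chloroperbenzoic acid, OOC(=O)c1cccc(Cl)c1
Why: Prilezhaev epoxidation picks the remote, more electron-rich trisubstituted alkene because the 2,3-alkene is deactivated by the allylic silyloxy group; the new stereocentre is racemic and is destroyed in step 3.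

Step 3
Reactants: 3 racemic 6,7-epoxide of 2
Product: 4 (4Z)-6-(tert-butyldiphenylsilyloxy)-4-methylhex-4-enal
Conditions: H5IO6, THF/Et2O, 0 °C
Reagents that add atoms: none
Why: Periodic acid opens the epoxide to the glycol and then cleaves it (Malaprade cleavage), which trims the isopropylidene end to the aldehyde without touching the Z alkene or the silyl ether.

Step 4
Reactants: 4 (4Z)-6-(tert-butyldiphenylsilyloxy)-4-methylhex-4-enal, 5 dimethyl malonate
Product: 6 alkylidene malonate
Conditions: piperidine (cat.), AcOH (cat.), 4 Å MS, CH2Cl2, rt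
Reagents that add atoms: none
Why: Knoevenagel condensation under buffered amine catalysis; the two ester groups are identical, so the new alkene raises no stereochemical question at this stage.

Step 5
Reactants: 6 alkylidene malonate
Product: 7 2-alkylidenepropane-1,3-diol
Conditions: DIBAL-H (iBu2AlH, 5 equiv), CH2Cl2, −78 to 0 °C, then aqueous work-up
Reagents that add atoms: none
Why: Exhaustive 1,2-reduction of both conjugated esters gives the diol, because the Lewis-acidic hydride favours carbonyl attack over conjugate attack.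

Step 6
Reactants: 7 2-alkylidenepropane-1,3-diol
Product: 8 (2E,6Z)-8-(tert-butyldiphenylsilyloxy)-2-(hydroxymethyl)-6-methylocta-2,6-dienal
Conditions: MnO2, CH2Cl2, 0 °C to rt
Reagents that add atoms: none
Why: Allylic oxidation on the MnO2 surface should take the less hindered CH2OH trans to the chain, giving the strain-free E enal that fixes the C6–Cα=Cβ geometry of the target, and should stop there because the remaining alcohol now sits on an electron-poor alkene.

Step 7
Reactants: 8 (2E,6Z)-8-(tert-butyldiphenylsilyloxy)-2-(hydroxymethyl)-6-methylocta-2,6-dienal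
Product: 9 (2E,6Z)-2-(acetoxymethyl)-8-(tert-butyldiphenylsilyloxy)-6-methylocta-2,6-dienal
Conditions: Ac2O, pyridine, CH2Cl2, 0 °C
Reagents that add atoms: acetic anhydride, CC(=O)OC(C)=O
Why: Acetylation without a nucleophilic catalyst installs the acetate of the target and avoids SN2′ displacement at the activated allylic position.

Step 8
Reactants: 10 5-bromo-2-methylpent-2-ene, 11 acrolein
Product: 13 (±)-7-methylocta-1,6-dien-3-ol, via Grignard reagent 12 (not isolated)
Conditions: Mg, THF, rt; 11, −78 °C; aq. NH4Cl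
Reagents that add atoms: none
Why: Grignard formation and 1,2-addition to acrolein at low temperature give the racemic secondary allylic alcohol that holds C3, C4, C5 and the homoprenyl arm.

Step 9
Reactants: 13 (±)-7-methylocta-1,6-dien-3-ol
Product: 14 (S)-7-methylocta-1,6-dien-3-ol
Conditions: Ti(OiPr)4 (cat.), D-(−)-diisopropyl tartrate (cat.), t-BuOOH (0.6 equiv), 4 Å MS, CH2Cl2, −20 °C
Reagents that add atoms: none
Why: In the Sharpless kinetic resolution the titanium–tartrate complex from the D-(−)-tartrate epoxidises the (R)-alcohol much faster, so the (S)-alcohol is left and the remote alkene, which has no directing hydroxyl, is untouched; this sets the C3 stereocentre that later controls C6.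

Step 10
Reactants: 14 (S)-7-methylocta-1,6-dien-3-ol
Product: 15 (S)-7-methylocta-1,6-dien-3-yl N,N-diisopropylcarbamate
Conditions: iPr2NC(O)Cl, Et3N, CH2Cl2, reflux
Reagents that add atoms: N,N-diisopropylcarbamoyl chloride, CC(C)N(C(C)C)C(Cl)=O
Why: Carbamoylation takes place at oxygen, so C3 keeps its configuration, and it installs the directing and leaving group for lithiation–borylation.

Step 11
Reactants: 15 (S)-7-methylocta-1,6-dien-3-yl N,N-diisopropylcarbamate, 16 bis(pinacolatoboryl)methane, 9 (2E,6Z)-2-(acetoxymethyl)-8-(tert-butyldiphenylsilyloxy)-6-methylocta-2,6-dienal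
Product: 21 (2Z,5R,6E,10Z)-6-(acetoxymethyl)-12-(tert-butyldiphenylsilyloxy)-10-methyl-2-(4-methylpent-3-enyl)dodeca-2,6,10-triene-1,5-diol, via lithiated carbamate 17 (not isolated), via boronate complex 18 (not isolated), via tertiary bis(boronate) 19 (not isolated), via boryl ether 20 (not isolated)
Conditions: s-BuLi, TMEDA, Et2O, −78 °C; 16, −78 °C, then 35 °C; 9, toluene, 50 °C; 30% H2O2, pH 7 phosphate buffer, THF, 0 °C
Reagents that add atoms: hydrogen peroxide, OO
Why: s-BuLi/TMEDA removes the carbamate-activated allylic C3–H of 15 with retention, the configurationally stable organolithium 17 adds to one boron of 16 to give 18, and on warming the CH2Bpin group (the future C2) migrates from boron to C3 anti to the departing carbamate (lithiation–borylation, a stereospecific 1,2-metallate rearrangement), which forms C2–C3 and gives (R)-19. The same boron then binds the aldehyde oxygen of 9 and delivers C5 to C6 through a closed six-membered chair (allylboration with allylic transposition), which forms C5–C6 and the C3=C4 alkene in 20, and buffered H2O2 turns the remaining allylic C–B bond into the C2 hydroxyl. The closest known reaction types are the one-pot lithiation–borylation–allylboration of allylic boronic esters, the homologation of diborylmethane with lithiated carbamates, and the allylation–oxidation of 1,2-bis(boronates). No ring is closed in this step. C6 is set by chirality transfer from C3: with the side chain of 9 equatorial and CH2Bpin pseudo-axial, (R)-19 reaches the aldehyde face that gives (R)-C6 together with the Z alkene. The step needs α- over γ-borylation (helped by precoordination of lithium to a pinacol oxygen at the carbanion carbon), 1,2- over 1,4-addition (inherent to the closed chair) and axial placement of CH2Bpin rather than of the homoprenyl chain (expected because the pinacol methyl groups crowd the pseudo-equatorial site, which the slim unbranched chain tolerates better); this last selectivity is the least secure, and the minor E isomer carries (S)-C6, cannot lactonise and is removed by chromatography here.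

Step 12
Reactants: 21 (2Z,5R,6E,10Z)-6-(acetoxymethyl)-12-(tert-butyldiphenylsilyloxy)-10-methyl-2-(4-methylpent-3-enyl)dodeca-2,6,10-triene-1,5-diol
Product: 24 (6R)-6-[(2E,6Z)-1-acetoxy-8-(tert-butyldiphenylsilyloxy)-6-methylocta-2,6-dien-2-yl]-3-(4-methylpent-3-enyl)-5,6-dihydro-2H-pyran-2-one, via hydroxy enal 22 (not isolated), via lactol 23 (not isolated)
Conditions: TEMPO (cat.), PhI(OAc)2 (2.5 equiv), CH2Cl2, rt
Reagents that add atoms: none
Why: In this oxidative lactonisation of a 1,5-diol, the oxoammonium species takes the primary allylic alcohol in preference to the secondary one, the Z hydroxy enal 22 closes by 6-exo-trig attack of the C6 hydroxyl on C2 to lactol 23, and a second oxidation gives the lactone with C6 untouched.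

Step 13
Reactants: 24 (6R)-6-[(2E,6Z)-1-acetoxy-8-(tert-butyldiphenylsilyloxy)-6-methylocta-2,6-dien-2-yl]-3-(4-methylpent-3-enyl)-5,6-dihydro-2H-pyran-2-one
Product: 25 (6R)-6-[(2E,6Z)-1-acetoxy-8-hydroxy-6-methylocta-2,6-dien-2-yl]-3-(4-methylpent-3-enyl)-5,6-dihydro-2H-pyran-2-one
Conditions: HF·pyridine, pyridine, THF, 0 °C to rt
Reagents that add atoms: none
Why: Fluoride-driven Si–O cleavage under buffered, non-basic conditions frees the Z allylic alcohol and leaves the acetate, the lactone and C6 unchanged.

Compound list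
1 | nerol, (2Z)-3,7-dimethylocta-2,6-dien-1-ol | CC(C)=CCC/C(C)=C\CO | starting material
2 | neryl tert-butyldiphenylsilyl ether | CC(C)=CCC/C(C)=C\CO[Si](c1ccccc1)(c1ccccc1)C(C)(C)C | intermediate
3 | racemic 6,7-epoxide of 2 | CC1(C)OC1CC/C(C)=C\CO[Si](c1ccccc1)(c1ccccc1)C(C)(C)C | intermediate
4 | (4Z)-6-(tert-butyldiphenylsilyloxy)-4-methylhex-4-enal | O=CCC/C(C)=C\CO[Si](c1ccccc1)(c1ccccc1)C(C)(C)C | intermediate
5 | dimethyl malonate | COC(=O)CC(=O)OC | starting material
6 | alkylidene malonate, dimethyl 2-[(4Z)-6-(tert-butyldiphenylsilyloxy)-4-methylhex-4-enylidene]malonate | COC(=O)C(=CCC/C(C)=C\CO[Si](c1ccccc1)(c1ccccc1)C(C)(C)C)C(=O)OC | intermediate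
7 | 2-alkylidenepropane-1,3-diol, 2-[(4Z)-6-(tert-butyldiphenylsilyloxy)-4-methylhex-4-enylidene]propane-1,3-diol | OCC(CO)=CCC/C(C)=C\CO[Si](c1ccccc1)(c1ccccc1)C(C)(C)C | intermediate
8 | (2E,6Z)-8-(tert-butyldiphenylsilyloxy)-2-(hydroxymethyl)-6-methylocta-2,6-dienal | OC/C(=C\CC/C(C)=C\CO[Si](c1ccccc1)(c1ccccc1)C(C)(C)C)C=O | intermediate
9 | (2E,6Z)-2-(acetoxymethyl)-8-(tert-butyldiphenylsilyloxy)-6-methylocta-2,6-dienal | CC(=O)OC/C(=C\CC/C(C)=C\CO[Si](c1ccccc1)(c1ccccc1)C(C)(C)C)C=O | intermediate
10 | 5-bromo-2-methylpent-2-ene | CC(C)=CCCBr | starting material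
11 | acrolein | C=CC=O | starting material
12 | Grignard reagent, (4-methylpent-3-enyl)magnesium bromide | CC(C)=CCC[Mg]Br | intermediate
13 | (±)-7-methylocta-1,6-dien-3-ol | C=CC(O)CCC=C(C)C | intermediate
14 | (S)-7-methylocta-1,6-dien-3-ol | C=C[C@@H](O)CCC=C(C)C | intermediate
15 | (S)-7-methylocta-1,6-dien-3-yl N,N-diisopropylcarbamate | C=C[C@@H](OC(=O)N(C(C)C)C(C)C)CCC=C(C)C | intermediate
16 | bis(pinacolatoboryl)methane | CC1(C)OB(CB2OC(C)(C)C(C)(C)O2)OC1(C)C | starting material
17 | lithiated carbamate (lithium at C3, retention) | C=C[C@@]([Li])(OC(=O)N(C(C)C)C(C)C)CCC=C(C)C | intermediate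
18 | boronate complex (lithium salt) | C=C[C@@]([B-]1(CB2OC(C)(C)C(C)(C)O2)OC(C)(C)C(C)(C)O1)(OC(=O)N(C(C)C)C(C)C)CCC=C(C)C.[Li+] | intermediate
19 | tertiary bis(boronate), (R)-3-(pinacolatoboryl)-3-(pinacolatoborylmethyl)-7-methylocta-1,6-diene | C=C[C@](B1OC(C)(C)C(C)(C)O1)(CB1OC(C)(C)C(C)(C)O1)CCC=C(C)C | intermediate
20 | boryl ether, C6–O–Bpin adduct that carries the (Z)-allylic CH2Bpin group | CC(=O)OC/C(=C\CC/C(C)=C\CO[Si](c1ccccc1)(c1ccccc1)C(C)(C)C)[C@H](OB1OC(C)(C)C(C)(C)O1)C/C=C(\CB1OC(C)(C)C(C)(C)O1)CCC=C(C)C | intermediate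
21 | (2Z,5R,6E,10Z)-6-(acetoxymethyl)-12-(tert-butyldiphenylsilyloxy)-10-methyl-2-(4-methylpent-3-enyl)dodeca-2,6,10-triene-1,5-diol | CC(=O)OC/C(=C\CC/C(C)=C\CO[Si](c1ccccc1)(c1ccccc1)C(C)(C)C)[C@H](O)C/C=C(\CO)CCC=C(C)C | intermediate
22 | hydroxy enal (C2 aldehyde of 21) | CC(=O)OC/C(=C\CC/C(C)=C\CO[Si](c1ccccc1)(c1ccccc1)C(C)(C)C)[C@H](O)C/C=C(\C=O)CCC=C(C)C | intermediate
23 | lactol (C2 epimers) | CC(=O)OC/C(=C\CC/C(C)=C\CO[Si](c1ccccc1)(c1ccccc1)C(C)(C)C)[C@H]1CC=C(CCC=C(C)C)C(O)O1 | intermediate
24 | (6R)-6-[(2E,6Z)-1-acetoxy-8-(tert-butyldiphenylsilyloxy)-6-methylocta-2,6-dien-2-yl]-3-(4-methylpent-3-enyl)-5,6-dihydro-2H-pyran-2-one | CC(=O)OC/C(=C\CC/C(C)=C\CO[Si](c1ccccc1)(c1ccccc1)C(C)(C)C)[C@H]1CC=C(CCC=C(C)C)C(=O)O1 | intermediate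
25 | (6R)-6-[(2E,6Z)-1-acetoxy-8-hydroxy-6-methylocta-2,6-dien-2-yl]-3-(4-methylpent-3-enyl)-5,6-dihydro-2H-pyran-2-one | CC(=O)OC/C(=C\CC/C(C)=C\CO)[C@H]1CC=C(CCC=C(C)C)C(=O)O1 | target

Total step count: 13. Longest linear sequence: 10 steps (steps 1–7, then 11–13).

Steps most likely to fail

**Step 11.** Three things may go wrong:
- The two CH2-type groups on C3 may be poorly discriminated between the axial and equatorial sites, which costs E/Z control and half of the material.
- The lithiated carbamate may be borylated at the unhindered γ-carbon.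
- Allyl transfer from the tertiary boronate to the α-branched enal may be slow.

The fallback sets out from 9 and comes back at 24. Brown allylation of 9 with the Ipc2B(allyl) reagent derived from (−)-α-pinene (Et2O, −78 °C, NaBO3 work-up) gives the (R)-homoallylic alcohol F1. Acryloyl chloride/Et3N converts it into the acrylate F2. Ring-closing metathesis with second-generation Grubbs catalyst closes the C3-unsubstituted dihydropyranone F3. I2/pyridine gives the 3-iodolactone F4. Negishi coupling of F4 with (4-methylpent-3-enyl)zinc bromide F5 (from 10, Zn, LiCl, THF) under PdCl2(dppf) catalysis installs the homoprenyl arm and gives 24.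

**Step 6.** The two allylic CH2OH groups may be poorly differentiated, or oxidation may run on to the dialdehyde. The fallback sets out from 7 and comes back at 9, and it separates the two positions by a bulky protecting group instead of by the oxidant. TBSCl (1 equiv), imidazole, −20 °C silylates the less hindered CH2OH trans to the chain and gives the mono-TBS ether F6. Ac2O/pyridine gives the acetate F7. Brief HF·pyridine removes the TBS group in the presence of the TBDPS group and gives the primary alcohol F8. Dess–Martin periodinane oxidises F8 to 9.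

**Step 4.** The enolisable aldehyde may undergo self-aldol reaction, and base may move the new alkene out of conjugation. The fallback sets out from 4 and comes back at 7, and it builds the alkylidene unit on a symmetric ketone.
- NaBH4 reduces 4 to the alcohol F9.
- I2/PPh3/imidazole (Appel-type iodination) gives the iodide F10.
- PPh3 in MeCN at reflux gives the phosphonium iodide F11.
- NaHMDS followed by 2,2-dimethyl-1,3-dioxan-5-one (Wittig olefination, no E/Z question) gives the alkylidene dioxane F12.
- 80% AcOH at rt releases 7.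

Further compounds
F1 | step 11 | (4R,5E,9Z)-5-(acetoxymethyl)-11-(tert-butyldiphenylsilyloxy)-9-methylundeca-1,5,9-trien-4-ol | CC(=O)OC/C(=C\CC/C(C)=C\CO[Si](c1ccccc1)(c1ccccc1)C(C)(C)C)[C@H](O)CC=C
F2 | step 11 | acrylate of F1 | CC(=O)OC/C(=C\CC/C(C)=C\CO[Si](c1ccccc1)(c1ccccc1)C(C)(C)C)[C@H](OC(=O)C=C)CC=C
F3 | step 11 | (6R)-dihydropyranone without the C3 chain | CC(=O)OC/C(=C\CC/C(C)=C\CO[Si](c1ccccc1)(c1ccccc1)C(C)(C)C)[C@H]1CC=CC(=O)O1
F4 | step 11 | (6R)-3-iodo-dihydropyranone | CC(=O)OC/C(=C\CC/C(C)=C\CO[Si](c1ccccc1)(c1ccccc1)C(C)(C)C)[C@H]1CC=C(I)C(=O)O1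
F5 | step 11 | (4-methylpent-3-enyl)zinc bromide | CC(C)=CCC[Zn]Br
F6 | step 6 | mono-TBS ether of 7 (TBS on the CH2OH trans to the chain) | OC/C(=C\CC/C(C)=C\CO[Si](c1ccccc1)(c1ccccc1)C(C)(C)C)CO[Si](C)(C)C(C)(C)C
F7 | step 6 | acetate of F6 | CC(=O)OC/C(=C\CC/C(C)=C\CO[Si](c1ccccc1)(c1ccccc1)C(C)(C)C)CO[Si](C)(C)C(C)(C)C
F8 | step 6 | (2Z,6Z)-2-(acetoxymethyl)-8-(tert-butyldiphenylsilyloxy)-6-methylocta-2,6-dien-1-ol | CC(=O)OC/C(=C\CC/C(C)=C\CO[Si](c1ccccc1)(c1ccccc1)C(C)(C)C)CO
F9 | step 4 | (4Z)-6-(tert-butyldiphenylsilyloxy)-4-methylhex-4-en-1-ol | OCCC/C(C)=C\CO[Si](c1ccccc1)(c1ccccc1)C(C)(C)C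
F10 | step 4 | (4Z)-6-(tert-butyldiphenylsilyloxy)-1-iodo-4-methylhex-4-ene | ICCC/C(C)=C\CO[Si](c1ccccc1)(c1ccccc1)C(C)(C)C
F11 | step 4 | [(4Z)-6-(tert-butyldiphenylsilyloxy)-4-methylhex-4-enyl]triphenylphosphonium iodide | [I-].C(CC/C(C)=C\CO[Si](c1ccccc1)(c1ccccc1)C(C)(C)C)[P+](c1ccccc1)(c1ccccc1)c1ccccc1
F12 | step 4 | 5-alkylidene-2,2-dimethyl-1,3-dioxane | CC1(C)OCC(=CCC/C(C)=C\CO[Si](c2ccccc2)(c2ccccc2)C(C)(C)C)CO1
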